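**Plan**
- **Bonds cut, in retrosynthetic order:** the five O–CH3 bonds. Then, together, the C5–CH(CH3) bond (ten-membered ring) and the C4=C(aryl) bond (ring D). Then the ring A–O bond of the diaryl ether, and last the two aryl–C(=O) bonds and the ethylidene C=C of a six-carbon chain.
- **Enabling feature:** outside the naphthalene, ring D holds only three carbons, CH(CH3)–CH–C(aryl)=. They span the peri carbons C5 (ring B, next to the ether oxygen on C6) and C4 (ring C) of a 1,3,6,8-tetraoxygenated naphthalene. Read backwards they are the β-carbon, α-carbon and carbonyl carbon of an α-ethylidene aryl ketone.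
- **Forward order:** the chain comes first (half ester, ring E ketone, ethylidene, ring A ketone). A C2-symmetric naphthalenediol (rings B and C) is then hung on ring A as an aryl ether, the macrocycle and ring D close in one acid-promoted operation, and demethylation ends the route. Rings A, B, C and E are bought as arenes.
- **Stereochemistry:** the chain methyl centre (S in the target) is bought with methyl hydrogen (R)-3-methylglutarate. It steers the benzylic centre (R) through allylic strain in the tethered closure, and the methine (R) settles trans to the benzylic methyl by equilibration.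

Key step: step 8

Labels: naphthalene carbons keep the numbering of 1,3,6,8-tetraoxygenated naphthalene (ring C = C1–C4, ring B = C5–C8). Ring A is the benzene ring of the macrocyclic ketone and ring E the pendant 2,6-dioxygenated phenyl. Ca = chain CH(CH3), Cb = benzylic CH(CH3), Cm = the methine between them.

Assumption: the C1 oxygen is carried as a methyl ether, so water leaves in the key step through the C3=O (ortho) quinone methide; after demethylation the vinylogous acid O=C–CH=C–OH of ring C is taken to tautomerise freely to the 1-oxo-3-hydroxy form drawn for the target, which is held by the hydrogen bond to the C8 hydroxyl.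

Step 1
Reactants: 1 methyl hydrogen (R)-3-methylglutarate; 2 1,3-dimethoxybenzene
Product: 6 methyl (3R)-5-(2,6-dimethoxyphenyl)-3-methyl-5-oxopentanoate, via acid chloride 3 (not isolated), via aryllithium 4 (not isolated), via arylzinc chloride 5 (not isolated)
Conditions: 1, (COCl)2, DMF (cat.), CH2Cl2, 0 °C, evaporate; 2, n-BuLi, THF, 0 °C to rt, then ZnCl2, 0 °C; combine, Pd(PPh3)4 (5 mol %), THF, 0 °C to rt
Reagents that add atoms: oxalyl chloride, O=C(Cl)C(=O)Cl (Cl of 3); n-butyllithium, [Li]CCCC (Li of 4); zinc chloride, [Zn+2].[Cl-].[Cl-] (ZnCl of 5)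
Why: Directed ortho-lithiation between the two methoxy groups, transmetalation to zinc and Negishi acylation under zerovalent palladium catalysis should join the aryl group to the acid chloride only, because an arylzinc chloride leaves a methyl ester alone, and the cold, base-free formation of 3 should keep the two chain ends from exchanging, so that the stereocentre (β to both carbonyl groups) is carried over unchanged.

Step 2
Reactants: 6 methyl (3R)-5-(2,6-dimethoxyphenyl)-3-methyl-5-oxopentanoate; 7 acetaldehyde
Product: 9 methyl (3S)-4-(2,6-dimethoxybenzoyl)-5-hydroxy-3-methylhexanoate (mixture at C4 and C5), via lithium enolate 8 (not isolated)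
Conditions: LiHMDS, THF, −78 °C; 7 (3 equiv), −78 °C; AcOH quench at −78 °C
Reagents that add atoms: lithium hexamethyldisilazide, [Li+].C[Si](C)(C)[N-][Si](C)(C)C (Li of 8)
Why: Crossed aldol addition in which LiHMDS should take the ketone α-proton in preference to the less acidic ester α-proton, the lithium enolate adds to the unhindered aldehyde, and the two new centres (formed as a mixture) are erased in step 3.

Step 3
Reactants: 9 methyl (3S)-4-(2,6-dimethoxybenzoyl)-5-hydroxy-3-methylhexanoate
Product: 11 methyl (3S,4E)-4-(2,6-dimethoxybenzoyl)-3-methylhex-4-enoate, via mesylate 10 (not isolated)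
Conditions: MsCl, Et3N, CH2Cl2, 0 °C; then DBU, rt
Reagents that add atoms: methanesulfonyl chloride, CS(=O)(=O)Cl (mesyl group of 10)
Why: Mesylation followed by DBU-induced E1cB elimination of the β-mesyloxy ketone should give, from every aldol diastereomer, the more stable E-alkene in which the new methyl group lies anti to the aroyl group.

Step 4
Reactants: 11 methyl (3S,4E)-4-(2,6-dimethoxybenzoyl)-3-methylhex-4-enoate
Product: 12 (3S,4E)-4-(2,6-dimethoxybenzoyl)-3-methylhex-4-enoic acid
Conditions: LiOH, THF/H2O, 0 °C to rt; then 1 M HCl
Reagents that add atoms: lithium hydroxide, [Li+].[OH-]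
Why: Saponification of an unhindered methyl ester under conditions at which the hindered trisubstituted enone and the non-acidic stereocentre should stay untouched.

Step 5
Reactants: 12 (3S,4E)-4-(2,6-dimethoxybenzoyl)-3-methylhex-4-enoic acid; 13 1-fluoro-3-methoxybenzene
Product: 17 (3S,4E)-4-(2,6-dimethoxybenzoyl)-1-(2-fluoro-6-methoxyphenyl)-3-methylhex-4-en-1-one, via acid chloride 14 (not isolated), via aryllithium 15 (not isolated), via arylzinc chloride 16 (not isolated)
Conditions: 12, (COCl)2, DMF (cat.), CH2Cl2, 0 °C, evaporate; 13, n-BuLi, THF, −78 °C, then ZnCl2, −78 °C to rt; combine, Pd(PPh3)4 (5 mol %), THF, rt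
Reagents that add atoms: oxalyl chloride, O=C(Cl)C(=O)Cl (Cl of 14); n-butyllithium, [Li]CCCC (Li of 15); zinc chloride, [Zn+2].[Cl-].[Cl-] (ZnCl of 16)
Why: Ortho-lithiation at the carbon flanked by fluorine and methoxy at −78 °C (cold enough to hold back loss of LiF), transmetalation to the stable arylzinc chloride and Negishi acylation should deliver the second aryl ketone, since arylzinc halides add neither to the enone nor to the hindered ketone.

Step 6
Reactants: 18 1,8-dimethoxynaphthalene
Product: 20 4,5-dimethoxynaphthalene-2,7-diol, via bis(pinacol boronate) 19 (not isolated)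
Conditions: [Ir(OMe)(cod)]2 (1.5 mol %), 4,4'-di-tert-butyl-2,2'-bipyridine (3 mol %), B2pin2 (2.2 equiv), THF, 80 °C; evaporate; 30 % aq H2O2, THF, 0 °C to rt, under Ar
Reagents that add atoms: bis(pinacolato)diboron, CC1(C)OB(OC1(C)C)B1OC(C)(C)C(C)(C)O1 (boryl groups of 19); hydrogen peroxide, OO (hydroxyl oxygens of 20)
Why: Sterically governed iridium-catalysed C–H borylation should strike only C3–H and C6–H, because C2–H and C7–H are ortho to methoxy and C4–H and C5–H shield each other across the peri gap, and peroxide then replaces each C–B bond by C–OH at the same carbon.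

Step 7
Reactants: 17 (3S,4E)-4-(2,6-dimethoxybenzoyl)-1-(2-fluoro-6-methoxyphenyl)-3-methylhex-4-en-1-one; 20 4,5-dimethoxynaphthalene-2,7-diol
Product: 21 seco diaryl ether, (3S,4E)-4-(2,6-dimethoxybenzoyl)-1-{2-[(7-hydroxy-4,5-dimethoxynaphthalen-2-yl)oxy]-6-methoxyphenyl}-3-methylhex-4-en-1-one
Conditions: 20 (3 equiv), Cs2CO3 (2 equiv), degassed DMSO, 80 °C, Ar
Reagents that add atoms: none
Why: Nucleophilic aromatic substitution by addition–elimination in which the caesium naphthoxide attacks the C–F carbon activated by the ortho ketone, the two hydroxyls of 20 are equivalent so that no regiochemical question arises, and the excess of diol should hold the reaction at monoarylation.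

Step 8
Reactants: 21 seco diaryl ether
Product: 24 penta-O-methyl ring-closed compound in its 3-oxo form (ring C = C1(OCH3)=C2H–C3(=O)–C4(=C–ring E); Ca S, Cb R, Cm R), via macrocyclic diketone 22 (not isolated), via ring D carbinol 23 (not isolated)
Conditions: (CF3SO2)2NH (0.5 equiv), (CF3)2CHOH/CH2Cl2 (1:4), 21 added by syringe pump to 1 mM, 0 °C to 40 °C
Reagents that add atoms: none
Why: Proposed new method: the acid protonates the enone oxygen, C5 (ortho to the ether oxygen on C6, para to the C8 methoxy group) adds to the ethylidene carbon and the enol tautomerises to macrocyclic diketone 22, C4 (ortho to the free C3 hydroxyl, para to the C1 methoxy group) then adds to the protonated ring E ketone to give carbinol 23, and ionisation of 23 with loss of the C3–OH proton expels water and leaves the ortho-quinone methide 24. The closest known reaction type is the acid-promoted Friedel–Crafts conjugate addition of a naphthol to an enone followed by cyclodehydration (peri-annulation to a phenalenone), which is established between two separate partners but not as the closure of a ten-membered ring that has to begin at the less electron-rich ring. The macrocycle closes 10-endo-trig (both alkene carbons become ring members) and ring D closes 6-exo-trig at the carbonyl carbon. Cb (R) is controlled by Ca: allylic 1,3-strain with the cis methyl group holds the Ca–H bond in the alkene plane, the CH2 arm that leads to the tether then lies over one face only, and C5 can reach the ethylidene carbon only from that face, while Cm (R) is α to the ketone in 22 and vinylogously acidic in 24 and should therefore settle trans to the Cb methyl group on ring D. The step needs C5 to win over C4, C2 and C7: the short tether allows a ten-membered ring only through C5 or C7 (C4 and C2 would need 12 and 14 ring atoms), arylation of an enone by such electron-rich rings is reversible in acid, and only the C5 adduct holds the ketone next to a peri carbon with an ortho hydroxyl, so that it alone drains away by irreversible loss of water. High dilution holds back bimolecular alkylation, and leaving only one free hydroxyl on ring C keeps the gap in nucleophilicity between the two rings small.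

Step 9
Reactants: 24 penta-O-methyl ring-closed compound
Product: 25 CNP0225737.1 (Ca S, Cb R, Cm R)
Conditions: BBr3 (12 equiv), CH2Cl2, −78 °C to rt; then H2O, 0 °C
Reagents that add atoms: none
Why: Lewis acid ether cleavage in which BBr3 should cleave the four aryl methyl ethers and the vinylogous methyl ester while leaving the diaryl ether intact, the freed vinylogous acid tautomerises to the hydrogen-bonded 1-oxo-3-hydroxy form, Ca and Cb carry no acidic hydrogen and Cm already sits in its more stable trans arrangement.

**Compound list**
1 | methyl hydrogen (R)-3-methylglutarate | C[C@H](CC(=O)O)CC(=O)OC | starting material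
2 | 1,3-dimethoxybenzene | COc1cccc(OC)c1 | starting material
3 | methyl (3S)-5-chloro-3-methyl-5-oxopentanoate | C[C@H](CC(=O)Cl)CC(=O)OC | intermediate
4 | 2,6-dimethoxyphenyllithium | [Li]c1c(OC)cccc1OC | intermediate
5 | (2,6-dimethoxyphenyl)zinc chloride | Cl[Zn]c1c(OC)cccc1OC | intermediate
6 | methyl (3R)-5-(2,6-dimethoxyphenyl)-3-methyl-5-oxopentanoate | C[C@H](CC(=O)c1c(OC)cccc1OC)CC(=O)OC | intermediate
7 | acetaldehyde | CC=O | starting material
8 | lithium enolate of 6 (ketone side, geometry open) | C[C@H](C=C([O-])c1c(OC)cccc1OC)CC(=O)OC.[Li+] | intermediate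
9 | methyl (3S)-4-(2,6-dimethoxybenzoyl)-5-hydroxy-3-methylhexanoate (mixture at C4, C5) | C[C@H](C(C(C)O)C(=O)c1c(OC)cccc1OC)CC(=O)OC | intermediate
10 | C5 methanesulfonate of 9 | C[C@H](C(C(C)OS(C)(=O)=O)C(=O)c1c(OC)cccc1OC)CC(=O)OC | intermediate
11 | methyl (3S,4E)-4-(2,6-dimethoxybenzoyl)-3-methylhex-4-enoate | C/C=C(\[C@@H](C)CC(=O)OC)C(=O)c1c(OC)cccc1OC | intermediate
12 | (3S,4E)-4-(2,6-dimethoxybenzoyl)-3-methylhex-4-enoic acid | C/C=C(\[C@@H](C)CC(=O)O)C(=O)c1c(OC)cccc1OC | intermediate
13 | 1-fluoro-3-methoxybenzene | COc1cccc(F)c1 | starting material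
14 | (3S,4E)-4-(2,6-dimethoxybenzoyl)-3-methylhex-4-enoyl chloride | C/C=C(\[C@@H](C)CC(=O)Cl)C(=O)c1c(OC)cccc1OC | intermediate
15 | 2-fluoro-6-methoxyphenyllithium | [Li]c1c(F)cccc1OC | intermediate
16 | (2-fluoro-6-methoxyphenyl)zinc chloride | Cl[Zn]c1c(F)cccc1OC | intermediate
17 | (3S,4E)-4-(2,6-dimethoxybenzoyl)-1-(2-fluoro-6-methoxyphenyl)-3-methylhex-4-en-1-one | C/C=C(\[C@@H](C)CC(=O)c1c(OC)cccc1F)C(=O)c1c(OC)cccc1OC | intermediate
18 | 1,8-dimethoxynaphthalene | COc1cccc2cccc(OC)c12 | starting material
19 | 2,2'-(4,5-dimethoxynaphthalene-2,7-diyl)bis(4,4,5,5-tetramethyl-1,3,2-dioxaborolane) | COc1cc(B2OC(C)(C)C(C)(C)O2)cc2cc(B3OC(C)(C)C(C)(C)O3)cc(OC)c12 | intermediate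
20 | 4,5-dimethoxynaphthalene-2,7-diol | COc1cc(O)cc2cc(O)cc(OC)c12 | intermediate
21 | seco diaryl ether (key-step precursor; 3S, 4E; C6–O–ring A, C1 and C8 OCH3, C3 OH) | C/C=C(\[C@@H](C)CC(=O)c1c(OC)cccc1Oc1cc(OC)c2c(OC)cc(O)cc2c1)C(=O)c1c(OC)cccc1OC | intermediate
22 | ten-membered macrocyclic diketone (C5–Cb bond made, Cm bears the 2,6-dimethoxybenzoyl group; Ca S, Cb R, Cm R) | C[C@H]1CC(=O)c2c(OC)cccc2Oc2cc(OC)c3c(OC)cc(O)cc3c2[C@H](C)[C@@H]1C(=O)c1c(OC)cccc1OC | intermediate
23 | ring D carbinol (C4 bonded to the former ketone carbon, tertiary OH, carbinol configuration open; Ca S, Cb R, Cm R) | C[C@H]1CC(=O)c2c(OC)cccc2Oc2cc(OC)c3c(OC)cc(O)c4c3c2[C@H](C)[C@@H]1C4(O)c1c(OC)cccc1OC | intermediate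
24 | penta-O-methyl ring-closed compound, 3-oxo quinone methide form (key-step product; Ca S, Cb R, Cm R) | C[C@H]1CC(=O)c2c(OC)cccc2Oc2cc(OC)c3c4c2[C@H](C)[C@@H]1C(c1c(OC)cccc1OC)=C4C(=O)C=C3OC | intermediate
25 | CNP0225737.1 (Ca S, Cb R, Cm R) | C[C@H]1CC(=O)c2c(O)cccc2Oc2cc(O)c3c4c2[C@H](C)[C@@H]1C(c1c(O)cccc1O)=C4C(O)=CC3=O | target

**Step count**
Total step count: 9. Longest linear sequence: 8 (steps 1 to 5 and 7 to 9, from 1). Step 6 is the one-step side branch.

**Steps most likely to fail**

**Step 8.**
- What may go wrong:
  - The first alkylation may start from ring C (C4, C2) or from C7 faster than these adducts revert.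
  - Chains may couple with each other in spite of the dilution.
  - The electron-rich ring E may be lost by acid-induced deacylation.
  - The two faces of the ethylidene carbon may be poorly differentiated.
  - The ring D alkene may drift by proton shift with loss of the methine configuration.
- Fallback (known chemistry, ring D first and the ether last). It sets out from 17 and 20. Treated together with (CF3SO2)2NH or CF3SO3H in CH2Cl2/(CF3)2CHOH at ordinary concentration, they should undergo the bimolecular naphthol–enone conjugate arylation and cyclodehydration. Because 20 is C2-symmetric, either peri carbon may begin. The ring that receives CH(CH3) keeps its hydroxyl next to the new bond, and the other ring becomes the quinone methide. This gives the ether-open fluoro phenalenone F1, whose isomers at Cb must be separated, since here allylic strain acts without the tether. Cs2CO3 in DMSO at high dilution then closes the ten-membered diaryl ether by intramolecular nucleophilic aromatic substitution, and the route is rejoined at 24.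

**Step 7.**
- What may go wrong:
  - Substitution may be slow because the doubly ortho-substituted ketone is twisted out of conjugation.
  - During the long heating the base may form the dienolate of the enone.
  - The naphthoxide may add to the enone in conjugate fashion.
  - A second arylation of the product may occur.
- Fallback (the enone is masked at the alcohol level while the ether is made). It sets out from 11. Luche reduction (NaBH4, CeCl3·7H2O, MeOH, −20 °C) gives the allylic alcohol F2, which K2CO3 closes to the δ-lactone F3. Aryllithium 15 opens F3 at −78 °C to the hydroxy ketone F4, whose alkene is no longer a Michael acceptor. Substitution with 20 (Cs2CO3, DMSO, 100 °C) gives the ether F5. MnO2 in CH2Cl2 then oxidises the alcohol, which is both allylic and benzylic, and the route is rejoined at 21.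

**Step 5.**
- What may go wrong:
  - The ortho-fluoro aryllithium may lose LiF before it is trapped by zinc.
  - Transmetalation of the doubly ortho-substituted arylzinc to acylpalladium may be slow, so that the acid chloride decays.
- Fallback (other acyl donor, other organometal, no base). It sets out from 12. EDC, DMAP and EtSH in CH2Cl2 give the S-ethyl thioester F6. Liebeskind–Srogl coupling with commercial (2-fluoro-6-methoxyphenyl)boronic acid (Pd2(dba)3, P(2-furyl)3, Cu(O2C-C4H3S), THF, 50 °C) rejoins the route at 17.

**Further compounds**
F1 | step 8 | ether-open fluoro phenalenone (ring D closed, C6–OH free, ring A still C–F; Ca S, Cb R, Cm R) | C[C@@H](CC(=O)c1c(OC)cccc1F)[C@H]1C(c2c(OC)cccc2OC)=C2C(=O)C=C(OC)c3c(OC)cc(O)c([C@@H]1C)c32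
F2 | step 7 | methyl (3S,4E)-4-[(2,6-dimethoxyphenyl)(hydroxy)methyl]-3-methylhex-4-enoate (carbinol centre open) | C/C=C(\[C@@H](C)CC(=O)OC)C(O)c1c(OC)cccc1OC
F3 | step 7 | (4S,5E)-6-(2,6-dimethoxyphenyl)-5-ethylidene-4-methyloxan-2-one (C6 open) | C/C=C1\[C@@H](C)CC(=O)OC1c1c(OC)cccc1OC
F4 | step 7 | (3S,4E)-4-[(2,6-dimethoxyphenyl)(hydroxy)methyl]-1-(2-fluoro-6-methoxyphenyl)-3-methylhex-4-en-1-one | C/C=C(\[C@@H](C)CC(=O)c1c(OC)cccc1F)C(O)c1c(OC)cccc1OC
F5 | step 7 | allylic alcohol analogue of 21 (ring E carbinol in place of the ketone) | C/C=C(\[C@@H](C)CC(=O)c1c(OC)cccc1Oc1cc(OC)c2c(OC)cc(O)cc2c1)C(O)c1c(OC)cccc1OC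
F6 | step 5 | S-ethyl (3S,4E)-4-(2,6-dimethoxybenzoyl)-3-methylhex-4-enethioate | C/C=C(\[C@@H](C)CC(=O)SCC)C(=O)c1c(OC)cccc1OC
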